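**Retrosynthetic overview**

1. Locants: ring A and ring B are the two resorcinol-type benzene rings; ring D (C7a, C8a) is the dihydrofuran fused to ring A, ring E (C7c, C8c) the dihydrofuran fused to ring B, and both benzene rings are fused to the seven-membered ring, whose alkene is C7b(aryl)=C8b(H). B4 is the ring B carbon between the oxygenated carbons B3 and B5; B6 is the ring B carbon bonded to C7b.
2. Target ⇒ (global O-demethylation) hexamethyl ether 26 ⇒ ring E opened across B4–C8c and O–C7c: core phenol 17 (rings A, B, D and the seven-membered ring) plus (E)-α-nitro-4-hydroxystilbene 23. They are joined in one enantioselective Friedel–Crafts / quinone-methide (3+2) annulation that closes ring E and sets C7c and C8c.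
3. Enabling feature: B4 is the only free carbon ortho to the single free phenol (B5–OH) and lies between two oxygenated carbons (B3, B5), while B6 is blocked by the seven-membered ring. C7c carries a 4-hydroxyphenyl group, so a nitro group placed there leaves through a p-quinone methide that the B5 oxygen captures.
4. 17 ⇒ ring D by enantioselective carbene C–H insertion (C7a–C8a) on the hydrazone of dibenzosuberenone 12 ⇒ seven-membered ring by Friedel–Crafts acylation (C8a–ring A) of a stilbene acid released from phthalide 7 ⇒ methyl 3,5-dimethoxybenzoate, 4-methoxybenzoyl chloride, a 3,5-dimethoxybenzyl Grignard reagent and 4-methoxybenzyl chloride. The B5 and ring A phenols are freed by carbonyl-directed demethylation.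
5. Order of ring formation: seven-membered ring (step 3), ring D (step 7), ring E (step 12).

Key step: step 12

**Remarks on the chemistry (assumptions)**

- The enantiomer of Rh2(PTAD)4 that delivers 15 (step 7) and the squaramide, quinidine- or quinine-derived, that delivers 26 (step 12) are each fixed in a first screen, and the route is written for them.
- Step 7 is assumed to give the 7a,8a-cis isomer kinetically. If the trans isomer forms directly, step 8 only removes the benzyl ether.

**Route**

Step 1
Reactants: 1 methyl 3,5-dimethoxybenzoate; 2 4-methoxybenzoyl chloride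
Product: 4 methyl 3-hydroxy-5-methoxy-2-(4-methoxybenzoyl)benzoate, via keto ester 3 (not isolated)
Conditions: AlCl3 (2.5 equiv), CH2Cl2, 0 °C → 40 °C; aq. HCl work-up
Reagents that add atoms: none
Why: Friedel–Crafts acylation should occur at the ring carbon ortho to the ester and para to a methoxy group, and the aluminium chelate of the new ketone should then cleave the one methoxy group ortho to it (the classical entry to 2-hydroxy-4-methoxybenzophenones), which singles out the future B5 oxygen; no stereocentre.

Step 2
Reactants: 4 methyl 3-hydroxy-5-methoxy-2-(4-methoxybenzoyl)benzoate; 5 3,5-dimethoxybenzylmagnesium chloride (3 equiv)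
Product: 7 racemic 3-(3,5-dimethoxybenzyl)-4-hydroxy-6-methoxy-3-(4-methoxyphenyl)isobenzofuran-1(3H)-one, via hydroxy ester 6 (not isolated)
Conditions: THF, −78 °C → 0 °C; aq. HCl work-up, rt
Reagents that add atoms: none
Why: Grignard 1,2-addition to the magnesium-chelated ortho-hydroxy diaryl ketone should be faster than attack on the flanked methyl ester, and the tertiary alkoxide lactonises onto that ester; the new quaternary centre is racemic and is destroyed in step 3.

Step 3
Reactants: 7 racemic phthalide
Product: 9 1-hydroxy-3,6,8-trimethoxy-11-(4-methoxyphenyl)-5H-dibenzo[a,d][7]annulen-5-one, via Z-stilbene acid 8 (not isolated)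
Conditions: P2O5 in CH3SO3H (1:10 w/w), 25 → 40 °C
Reagents that add atoms: none
Why: The strong acid should ionise the tertiary, doubly benzylic lactone C–O bond and give the triarylethylene acid by E1 elimination; its isomers interconvert by reprotonation, and only the (Z)-acid 8 can close the seven-membered ring by intramolecular Friedel–Crafts acylation at the ring A carbon ortho and para to methoxy groups, which is far more nucleophilic than the meta-to-methoxy carbon of the 4-methoxyphenyl ring that would give an anthrone; no stereocentre.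

Step 4
Reactants: 9 dibenzosuberenone
Product: 10 1,6-dihydroxy-3,8-dimethoxy-11-(4-methoxyphenyl)-5H-dibenzo[a,d][7]annulen-5-one
Conditions: BCl3 (2.5 equiv), CH2Cl2, −78 °C → 0 °C; aq. work-up
Reagents that add atoms: none
Why: Chelation-directed demethylation: BCl3 bound to the diaryl ketone should cleave only the methoxy group ortho to the carbonyl (ring A), freeing the oxygen that will enter ring D.

Step 5
Reactants: 10 dihydroxy ketone; 11 4-methoxybenzyl chloride (2.5 equiv)
Product: 12 3,8-dimethoxy-1,6-bis[(4-methoxybenzyl)oxy]-11-(4-methoxyphenyl)-5H-dibenzo[a,d][7]annulen-5-one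
Conditions: K2CO3, n-Bu4NI (cat.), DMF, 60 °C
Reagents that add atoms: none
Why: Williamson ether synthesis on both phenols; the ring A ether supplies C7a with its aryl group for the carbene insertion, and the ring B ether protects B5–OH until step 8.

Step 6
Reactants: 12 bis(4-methoxybenzyl) ether ketone
Product: 13 hydrazone of 12
Conditions: N2H4·H2O (10 equiv), AcOH (cat.), n-PrOH, 100 °C
Reagents that add atoms: hydrazine, NN
Why: Acid-catalysed condensation of the diaryl ketone with hydrazine gives the hydrazone, the precursor of the diazo compound; the ethers and the trisubstituted alkene are inert.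

Step 7
Reactants: 13 hydrazone
Product: 15 cis-dihydrofuran ether (7aR,8aS; ring D closed), via diazo compound 14 (not isolated)
Conditions: activated MnO2 (8 equiv), CH2Cl2, 0 °C, filtration; then dirhodium tetrakis[(1-adamantyl)(phthalimido)acetate], Rh2(PTAD)4 (1 mol%, ligand antipode chosen for the 7aR,8aS product), CH2Cl2, 0 °C → rt
Reagents that add atoms: none
Why: Dehydrogenation of the hydrazone to the diaryldiazomethane and intramolecular 1,5 C–H insertion of the derived donor/donor rhodium carbene into the benzylic C–H bond of the ring A ether (an established route to 2,3-diaryl-2,3-dihydrobenzofurans) should close ring D; the chiral carboxylate ligands select the carbene face and the enantiotopic hydrogen, setting C8a (S) and, kinetically, the 7a,8a-cis relationship, while the ring B ether, meta to the carbene carbon, cannot be reached.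

Step 8
Reactants: 15 cis-dihydrofuran ether
Product: 17 trans core phenol (7aS,8aS; B5–OH free), via cis phenol 16 (not isolated)
Conditions: CF3CO2H (10 vol%), pentamethylbenzene (5 equiv), CH2Cl2, 0 °C → rt
Reagents that add atoms: none
Why: Acidolysis of the 4-methoxybenzyl aryl ether (SN1, cation trapped by pentamethylbenzene in a Friedel–Crafts alkylation) and, under the same acid, reversible ionisation of the C7a–O bond to the 4-methoxybenzylic cation, which should re-close to the thermodynamically preferred 7a,8a-trans dihydrobenzofuran; C8a is untouched, so C7a becomes S under control of C8a.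

Step 9
Reactants: 18 1-bromo-4-(methoxymethoxy)benzene; 19 nitromethane (solvent and reactant)
Product: 20 1-(methoxymethoxy)-4-(nitromethyl)benzene
Conditions: Pd2(dba)3 (2.5 mol%), XPhos (6 mol%), Cs2CO3 (1.1 equiv), 3 Å MS, 50 °C
Reagents that add atoms: none
Why: Palladium-catalysed cross-coupling of the aryl bromide with the nitronate of nitromethane (α-arylation of a nitroalkane); the acetal is stable to carbonate.

Step 10
Reactants: 20 1-(methoxymethoxy)-4-(nitromethyl)benzene; 21 3,5-dimethoxybenzaldehyde
Product: 22 (E)-1,3-dimethoxy-5-{2-[4-(methoxymethoxy)phenyl]-2-nitroethenyl}benzene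
Conditions: n-BuNH2 (20 mol%), AcOH (20 mol%), toluene, 4 Å MS, 80 °C
Reagents that add atoms: none
Why: Amine-catalysed Knoevenagel (nitroaldol) condensation through the aldimine, with loss of water, should give the thermodynamically favoured (E)-α-nitrostilbene (nitro group anti to the β-aryl group).

Step 11
Reactants: 22 protected nitrostilbene
Product: 23 (E)-4-[2-(3,5-dimethoxyphenyl)-1-nitroethenyl]phenol
Conditions: HCl (3 M in MeOH), MeOH/CH2Cl2, 40 °C
Reagents that add atoms: none
Why: Acid-catalysed acetal exchange removes the methoxymethyl group as dimethoxymethane; the nitroalkene is stable to acid.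

Step 12
Reactants: 17 trans core phenol; 23 (E)-4-[2-(3,5-dimethoxyphenyl)-1-nitroethenyl]phenol (1.5 equiv)
Product: 26 hexamethyl ether (7aS,8aS,7cR,8cR; ring E closed), via nitroalkane 24 (not isolated), via quinone methide 25 (not isolated)
Conditions: squaramide from 9-amino-9-deoxy-epi-quinidine or 9-amino-9-deoxy-epi-quinine and 3,5-bis(trifluoromethyl)aniline (10 mol%, pseudoenantiomer chosen for the 8cR product), NaHCO3 (2 equiv), CHCl3, 0 °C → rt
Reagents that add atoms: none
Why: Proposed new method: the squaramide N–H bonds bind the nitro group of 23 and the quinuclidine nitrogen binds the B5–OH of 17, so that B4, the only free ortho carbon, adds to the β-carbon (C8c) of the nitroalkene in an ortho-Friedel–Crafts (Michael) step; the nitronate is protonated to nitroalkane 24, whose 4-hydroxyphenyl group then expels nitrite (vinylogous E1cB, hydrogencarbonate as base) to give p-quinone methide 25, and the B5 oxygen adds to C7c. The closest known reaction types are the squaramide- or thiourea-catalysed Friedel–Crafts/O-alkylation domino of naphthols and electron-rich phenols with (Z)-α-bromonitroalkenes to trans-2,3-dihydroarenofurans and the base-induced generation of p-quinone methides from 4-hydroxybenzyl sulfones; new is that nitrite is the leaving group and that the carbon next to oxygen carries an aryl group. Ring E closes in a formal (3+2) annulation, C–C bond first and then C–O bond by a 5-exo-trig oxa-1,6-addition. C8c is set by the catalyst in the C–C bond-forming step (the remote core stereocentres are not expected to interfere), and C7c by the kinetic and thermodynamic preference for the 2,3-trans-diaryl arrangement in the reversible quinone methide closure. The step needs B4 over B2/B6 and O(B5) over O(B3) selectivity, which the substrate secures because B6 is blocked by the seven-membered ring, B3 is a methyl ether and the para carbon B2 is not reached by the hydrogen-bond-templated ortho delivery; C8c over C7c attack follows from the polarisation by the nitro group.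

Step 13
Reactants: 26 hexamethyl ether
Product: 27 target compound CNP0325907.1 (7aS,8aS,7cR,8cR)
Conditions: BBr3 (12 equiv), CH2Cl2, −78 °C → 0 °C; MeOH, then aq. NaHCO3
Reagents that add atoms: none
Why: Lewis-acid cleavage (SN2 at methyl) of all six aryl methyl ethers; the free phenol and each newly freed oxygen become weakly donating aryl borates, which should disfavour ionisation of the two benzylic C7–O bonds, and any ring that opens is expected to re-close to the trans isomer, so the four stereocentres are kept.

**Compound list**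

1 | methyl 3,5-dimethoxybenzoate | COC(=O)c1cc(OC)cc(OC)c1 | starting material
2 | 4-methoxybenzoyl chloride | COc1ccc(cc1)C(Cl)=O | starting material
3 | methyl 3,5-dimethoxy-2-(4-methoxybenzoyl)benzoate | COC(=O)c1cc(OC)cc(OC)c1C(=O)c1ccc(OC)cc1 | intermediate (not isolated)
4 | methyl 3-hydroxy-5-methoxy-2-(4-methoxybenzoyl)benzoate | COC(=O)c1cc(OC)cc(O)c1C(=O)c1ccc(OC)cc1 | intermediate
5 | 3,5-dimethoxybenzylmagnesium chloride (commercial THF solution) | COc1cc(C[Mg]Cl)cc(OC)c1 | starting material
6 | methyl 2-[2-(3,5-dimethoxyphenyl)-1-hydroxy-1-(4-methoxyphenyl)ethyl]-3-hydroxy-5-methoxybenzoate (racemic, present as magnesium alkoxide) | COC(=O)c1cc(OC)cc(O)c1C(O)(Cc1cc(OC)cc(OC)c1)c1ccc(OC)cc1 | intermediate (not isolated)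
7 | 3-(3,5-dimethoxybenzyl)-4-hydroxy-6-methoxy-3-(4-methoxyphenyl)isobenzofuran-1(3H)-one (racemic) | O=C1OC(Cc2cc(OC)cc(OC)c2)(c2ccc(OC)cc2)c2c(O)cc(OC)cc12 | intermediate
8 | (Z)-2-[2-(3,5-dimethoxyphenyl)-1-(4-methoxyphenyl)ethenyl]-3-hydroxy-5-methoxybenzoic acid | OC(=O)c1cc(OC)cc(O)c1/C(c1ccc(OC)cc1)=C\c1cc(OC)cc(OC)c1 | intermediate (not isolated)
9 | 1-hydroxy-3,6,8-trimethoxy-11-(4-methoxyphenyl)-5H-dibenzo[a,d][7]annulen-5-one | COc1ccc(C2=Cc3cc(OC)cc(OC)c3C(=O)c3cc(OC)cc(O)c32)cc1 | intermediate
10 | 1,6-dihydroxy-3,8-dimethoxy-11-(4-methoxyphenyl)-5H-dibenzo[a,d][7]annulen-5-one | COc1ccc(C2=Cc3cc(OC)cc(O)c3C(=O)c3cc(OC)cc(O)c32)cc1 | intermediate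
11 | 4-methoxybenzyl chloride | COc1ccc(CCl)cc1 | starting material
12 | 3,8-dimethoxy-1,6-bis[(4-methoxybenzyl)oxy]-11-(4-methoxyphenyl)-5H-dibenzo[a,d][7]annulen-5-one | COc1ccc(C2=Cc3cc(OC)cc(OCc4ccc(OC)cc4)c3C(=O)c3cc(OC)cc(OCc4ccc(OC)cc4)c32)cc1 | intermediate
13 | hydrazone of 12 (C8a=N–NH2) | COc1ccc(C2=Cc3cc(OC)cc(OCc4ccc(OC)cc4)c3C(=NN)c3cc(OC)cc(OCc4ccc(OC)cc4)c32)cc1 | intermediate
14 | 5-diazo compound from 13 (C8a=N2) | COc1ccc(C2=Cc3cc(OC)cc(OCc4ccc(OC)cc4)c3C(=[N+]=[N-])c3cc(OC)cc(OCc4ccc(OC)cc4)c32)cc1 | intermediate (not isolated)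
15 | (7aR,8aS)-cis tetracycle: ring D closed, B5 O-(4-methoxybenzyl) ether, methyl ethers at ring A, B3 and both 4-oxyphenyl groups | COc1ccc(C2=Cc3cc(OC)cc4c3[C@H](c3cc(OC)cc(OCc5ccc(OC)cc5)c32)[C@H](c2ccc(OC)cc2)O4)cc1 | intermediate
16 | (7aR,8aS)-cis core phenol (B5–OH free) | COc1ccc(C2=Cc3cc(OC)cc4c3[C@H](c3cc(OC)cc(O)c32)[C@H](c2ccc(OC)cc2)O4)cc1 | intermediate (not isolated)
17 | (7aS,8aS)-trans core phenol: rings A, B, D and the seven-membered ring; B5–OH free; methyl ethers at ring A, B3 and both 4-oxyphenyl groups | COc1ccc(C2=Cc3cc(OC)cc4c3[C@H](c3cc(OC)cc(O)c32)[C@@H](c2ccc(OC)cc2)O4)cc1 | intermediate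
18 | 1-bromo-4-(methoxymethoxy)benzene | COCOc1ccc(Br)cc1 | starting material
19 | nitromethane | C[N+](=O)[O-] | starting material
20 | 1-(methoxymethoxy)-4-(nitromethyl)benzene | COCOc1ccc(C[N+](=O)[O-])cc1 | intermediate
21 | 3,5-dimethoxybenzaldehyde | COc1cc(C=O)cc(OC)c1 | starting material
22 | (E)-1,3-dimethoxy-5-{2-[4-(methoxymethoxy)phenyl]-2-nitroethenyl}benzene | [O-][N+](=O)/C(=C/c1cc(OC)cc(OC)c1)c1ccc(OCOC)cc1 | intermediate
23 | (E)-4-[2-(3,5-dimethoxyphenyl)-1-nitroethenyl]phenol | [O-][N+](=O)/C(=C/c1cc(OC)cc(OC)c1)c1ccc(O)cc1 | intermediate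
24 | (7aS,8aS,8cR)-nitroalkane: 17 carrying at B4 the 1-(3,5-dimethoxyphenyl)-2-(4-hydroxyphenyl)-2-nitroethyl group (C7c epimers) | COc1ccc(C2=Cc3cc(OC)cc4c3[C@H](c3cc(OC)c([C@@H](c5cc(OC)cc(OC)c5)C(c5ccc(O)cc5)[N+](=O)[O-])c(O)c32)[C@@H](c2ccc(OC)cc2)O4)cc1 | intermediate (not isolated)
25 | (7aS,8aS,8cR)-p-quinone methide: 17 carrying at B4 the 1-(3,5-dimethoxyphenyl)-2-(4-oxocyclohexa-2,5-dien-1-ylidene)ethyl group | COc1ccc(C2=Cc3cc(OC)cc4c3[C@H](c3cc(OC)c([C@@H](c5cc(OC)cc(OC)c5)C=C5C=CC(=O)C=C5)c(O)c32)[C@@H](c2ccc(OC)cc2)O4)cc1 | intermediate (not isolated)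
26 | (7aS,8aS,7cR,8cR)-hexamethyl ether of the target (all phenols methylated except the 4-hydroxyphenyl group on C7c) | COc1ccc(C2=Cc3cc(OC)cc4c3[C@H](c3cc(OC)c5c(c32)O[C@@H](c2ccc(O)cc2)[C@@H]5c2cc(OC)cc(OC)c2)[C@@H](c2ccc(OC)cc2)O4)cc1 | intermediate
27 | CNP0325907.1 (7aS,8aS,7cR,8cR) | Oc1ccc(C2=Cc3cc(O)cc4c3[C@H](c3cc(O)c5c(c32)O[C@@H](c2ccc(O)cc2)[C@@H]5c2cc(O)cc(O)c2)[C@@H](c2ccc(O)cc2)O4)cc1 | target

**Step count and risks**

Total step count: 13. Longest linear sequence: 10 steps (steps 1–8, 12 and 13).

Steps most likely to fail: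

1. Step 12 (the proposed method). C–C bond formation at the doubly ortho-substituted B4 may be too slow with the trisubstituted nitroalkene, facial control may be eroded, or the quinone methide may tautomerise to a stilbene before the oxygen closes the ring. The fallback uses known chemistry and closes ring E through the C–O bond instead. It sets out from 17: squaramide-catalysed ortho-Friedel–Crafts alkylation with commercial (E)-1,3-dimethoxy-5-(2-nitroethenyl)benzene, a disubstituted nitroalkene of the kind normally used in this reaction, should give nitroalkane F1 with C8c set by the catalyst. A buffered Nef reaction (aqueous TiCl3, NH4OAc) should give the aldehyde as its cyclic hemiacetal, lactol F2. Excess 4-methoxyphenylmagnesium bromide should add to the open hydroxy aldehyde to give diol F3. Catalytic p-toluenesulfonic acid should ionise the 4-methoxybenzylic alcohol so that the B5 oxygen closes ring E trans to the C8c aryl group, giving heptamethyl ether F4. BBr3 under the conditions of step 13 then comes back to the route at 27.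

2. Step 7. The chiral dirhodium catalyst may discriminate poorly between the enantiotopic hydrogens with the conformationally locked cyclic diaryl carbene, or azine and carbene-dimer formation may outrun the insertion. The fallback sets out from 12: LiN(i-Pr)2 (THF, −78 °C) should deprotonate the benzylic CH2 of the ring A ether, and the carbanion should add to the neighbouring ketone (intramolecular aldol-type closure of ortho-benzyloxy diaryl ketones) to give the racemic tertiary alcohol F5. Ionic deoxygenation (Et3SiH, BF3·OEt2, CH2Cl2, −78 °C) through the dibenzotropylium-type cation, with hydride delivered anti to the C7a aryl group, should give the racemic 7a,8a-cis ether F6. Preparative chromatography on a chiral stationary phase then separates the enantiomers; the (7aR,8aS) enantiomer is 15, where the route is rejoined.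

3. Step 3. The phthalide may fail to ionise and eliminate cleanly in the acylating medium, or the stilbene acid may oligomerise before it cyclises. The fallback sets out from 7: ionic hydrogenolysis of the tertiary benzylic lactone C–O bond (Et3SiH, CF3CO2H) should give the saturated acid F7. Friedel–Crafts cyclisation (P2O5 in CH3SO3H) should give the 10,11-dihydro ketone F8. Dehydrogenation with DDQ (dioxane, 80 °C), through the ortho-quinone methide of the free phenol, should install the C7b=C8b double bond and come back to the route at 9.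

Further compounds
F1 | step 12 | (7aS,8aS,8cR)-nitroalkane: 17 carrying at B4 the 1-(3,5-dimethoxyphenyl)-2-nitroethyl group | COc1ccc(C2=Cc3cc(OC)cc4c3[C@H](c3cc(OC)c([C@@H](c5cc(OC)cc(OC)c5)C[N+](=O)[O-])c(O)c32)[C@@H](c2ccc(OC)cc2)O4)cc1
F2 | step 12 | lactol: ring E closed with OH at C7c (anomers), 3,5-dimethoxyphenyl at C8c | COc1ccc(C2=Cc3cc(OC)cc4c3[C@H](c3cc(OC)c5c(c32)OC(O)[C@@H]5c2cc(OC)cc(OC)c2)[C@@H](c2ccc(OC)cc2)O4)cc1
F3 | step 12 | diol: 17 carrying at B4 the 1-(3,5-dimethoxyphenyl)-2-hydroxy-2-(4-methoxyphenyl)ethyl group (C7c epimers) | COc1ccc(C2=Cc3cc(OC)cc4c3[C@H](c3cc(OC)c([C@@H](c5cc(OC)cc(OC)c5)C(O)c5ccc(OC)cc5)c(O)c32)[C@@H](c2ccc(OC)cc2)O4)cc1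
F4 | step 12 | (7aS,8aS,7cR,8cR)-heptamethyl ether of the target | COc1ccc(C2=Cc3cc(OC)cc4c3[C@H](c3cc(OC)c5c(c32)O[C@@H](c2ccc(OC)cc2)[C@@H]5c2cc(OC)cc(OC)c2)[C@@H](c2ccc(OC)cc2)O4)cc1
F5 | step 7 | racemic tertiary alcohol: ring D closed with OH at C8a (C7a epimers), B5 O-(4-methoxybenzyl) ether | COc1ccc(C2=Cc3cc(OC)cc4c3C(O)(c3cc(OC)cc(OCc5ccc(OC)cc5)c32)C(c2ccc(OC)cc2)O4)cc1
F6 | step 7 | racemate of 15 (SMILES of its mirror-image component, 7aS,8aR) | COc1ccc(C2=Cc3cc(OC)cc4c3[C@@H](c3cc(OC)cc(OCc5ccc(OC)cc5)c32)[C@@H](c2ccc(OC)cc2)O4)cc1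
F7 | step 3 | racemic 2-[2-(3,5-dimethoxyphenyl)-1-(4-methoxyphenyl)ethyl]-3-hydroxy-5-methoxybenzoic acid | OC(=O)c1cc(OC)cc(O)c1C(Cc1cc(OC)cc(OC)c1)c1ccc(OC)cc1
F8 | step 3 | racemic 1-hydroxy-3,6,8-trimethoxy-11-(4-methoxyphenyl)-10,11-dihydro-5H-dibenzo[a,d][7]annulen-5-one | COc1ccc(C2Cc3cc(OC)cc(OC)c3C(=O)c3cc(OC)cc(O)c32)cc1
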